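**Retrosynthetic overview**
- Target ⇐ removal of three MOM ethers from the fully protected (E)-stilbene.
- Stilbene C=C ⇐ decarboxylative olefination (β-lactone, loss of CO2) of a 2,3-diaryl-3-hydroxypropanoic acid.
- Key C–C bond ⇐ intermolecular aldol addition (Ivanov type) of the dianion of 3,5-bis(methoxymethoxy)phenylacetic acid (fragment B) to 3-geranyl-4-(methoxymethoxy)benzaldehyde (fragment A).
- Fragment A ⇐ 3-bromo-4-hydroxybenzaldehyde + geranyl bromide (Br/Li exchange, copper-mediated allylation); fragment B ⇐ methyl 3,5-dihydroxyphenylacetate.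
- No ring is formed: both benzene rings are bought, and the (E)-geranyl olefin is carried in from geranyl bromide.

Assumption: the target has no stereocentre (it is achiral), so the stereochemical task reduces to the two E double bonds.

**Step 1**
Reactants: 1 3-bromo-4-hydroxybenzaldehyde
Product: 2 3-bromo-4-(methoxymethoxy)benzaldehyde
Conditions: MOMCl, i-Pr2NEt, CH2Cl2, 0 °C → rt
Reagents that add atoms: chloromethyl methyl ether (MOMCl), COCCl
Why: Williamson-type O-alkylation of an acidic phenol; the MOM ether tolerates all later basic and organometallic steps.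

**Step 2**
Reactants: 2 3-bromo-4-(methoxymethoxy)benzaldehyde
Product: 3 [3-bromo-4-(methoxymethoxy)phenyl]methanol
Conditions: NaBH4, MeOH, 0 °C
Reagents that add atoms: none
Why: Chemoselective borohydride reduction masks the aldehyde, which would not survive the aryllithium of step 4.

**Step 3**
Reactants: 3 [3-bromo-4-(methoxymethoxy)phenyl]methanol
Product: 4 {[3-bromo-4-(methoxymethoxy)phenyl]methoxy}(tert-butyl)dimethylsilane
Conditions: TBSCl, imidazole, DMF, rt
Reagents that add atoms: tert-butyldimethylsilyl chloride (TBSCl), CC(C)(C)[Si](C)(C)Cl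
Why: Standard silylation of a primary alcohol removes the acidic OH before metalation.

**Step 4**
Reactants: 4 {[3-bromo-4-(methoxymethoxy)phenyl]methoxy}(tert-butyl)dimethylsilane; 5 geranyl bromide [(2E)-1-bromo-3,7-dimethylocta-2,6-diene, ≥95% E]
Product: 8 tert-butyl({3-[(2E)-3,7-dimethylocta-2,6-dien-1-yl]-4-(methoxymethoxy)phenyl}methoxy)dimethylsilane, via aryllithium 6 (not isolated), via arylcopper 7 (not isolated)
Conditions: n-BuLi, THF, −78 °C; CuBr·SMe2 (1.1 equiv), −78 → −40 °C; 5, −40 °C → rt
Reagents that add atoms: none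
Why: Bromine–lithium exchange places the metal regiospecifically ortho to the OMOM group, and after transmetallation the arylcopper displaces the primary allylic bromide at its unhindered α-carbon (SN2-type allylic substitution), so the linear chain is attached with the E olefin untouched.

**Step 5**
Reactants: 8 tert-butyl({3-[(2E)-3,7-dimethylocta-2,6-dien-1-yl]-4-(methoxymethoxy)phenyl}methoxy)dimethylsilane
Product: 9 {3-[(2E)-3,7-dimethylocta-2,6-dien-1-yl]-4-(methoxymethoxy)phenyl}methanol
Conditions: Bu4NF (TBAF), THF, 0 °C → rt; H2O work-up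
Reagents that add atoms: none
Why: Fluoride-driven desilylation frees the primary alcohol and leaves the aryl MOM ether and both olefins alone.

**Step 6**
Reactants: 9 {3-[(2E)-3,7-dimethylocta-2,6-dien-1-yl]-4-(methoxymethoxy)phenyl}methanol
Product: 10 3-[(2E)-3,7-dimethylocta-2,6-dien-1-yl]-4-(methoxymethoxy)benzaldehyde
Conditions: MnO2 (excess), CH2Cl2, rt
Reagents that add atoms: none
Why: MnO2 oxidises the electron-rich benzylic alcohol selectively to the aldehyde without over-oxidation or attack on the trisubstituted olefins.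

**Step 7**
Reactants: 11 methyl 2-(3,5-dihydroxyphenyl)acetate
Product: 12 methyl 2-[3,5-bis(methoxymethoxy)phenyl]acetate
Conditions: MOMCl (3 equiv), i-Pr2NEt (4 equiv), CH2Cl2, 0 °C → rt
Reagents that add atoms: chloromethyl methyl ether (MOMCl), COCCl
Why: Double phenol O-alkylation with an amine base too weak to enolise the ester, so no C-alkylation occurs.

**Step 8**
Reactants: 12 methyl 2-[3,5-bis(methoxymethoxy)phenyl]acetate
Product: 13 2-[3,5-bis(methoxymethoxy)phenyl]acetic acid
Conditions: LiOH, THF/MeOH/H2O, rt; then 1 M HCl to pH 3, 0 °C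
Reagents that add atoms: lithium hydroxide, [Li+].[OH-]
Why: Ordinary saponification; aryl MOM ethers are stable to base and to the brief cold acidification.

**Step 9**
Reactants: 13 2-[3,5-bis(methoxymethoxy)phenyl]acetic acid (1.3 equiv); 10 3-[(2E)-3,7-dimethylocta-2,6-dien-1-yl]-4-(methoxymethoxy)benzaldehyde (1.0 equiv)
Product: 15 rac-(2S,3R)-2-[3,5-bis(methoxymethoxy)phenyl]-3-{3-[(2E)-3,7-dimethylocta-2,6-dien-1-yl]-4-(methoxymethoxy)phenyl}-3-hydroxypropanoic acid (anti major), via dilithium enediolate 14 (not isolated)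
Conditions: lithium diisopropylamide (LDA, 2.7 equiv), THF, −78 → 0 °C; 10, −78 °C → rt, 6 h; 1 M HCl to pH 3–4, 0 °C
Reagents that add atoms: none
Why: Ivanov-type intermolecular aldol addition of the arylacetic acid dianion to a non-enolisable aldehyde through a chair Zimmerman–Traxler transition state, with warming letting the dilithium aldolate equilibrate to the anti (2R*,3S*) acid; both new stereocentres are erased in step 10, so the diastereomer ratio is not critical.

**Step 10**
Reactants: 15 rac-(2S,3R)-2-[3,5-bis(methoxymethoxy)phenyl]-3-{3-[(2E)-3,7-dimethylocta-2,6-dien-1-yl]-4-(methoxymethoxy)phenyl}-3-hydroxypropanoic acid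
Product: 18 1-[(E)-2-{3-[(2E)-3,7-dimethylocta-2,6-dien-1-yl]-4-(methoxymethoxy)phenyl}ethenyl]-3,5-bis(methoxymethoxy)benzene, via acyl benzenesulfonate 16 (not isolated), via trans β-lactone 17 (not isolated)
Conditions: PhSO2Cl (2 equiv), pyridine, 0 °C, 16 h; then 60 °C, 2 h, dark
Reagents that add atoms: none
Why: Adam-type β-lactonisation by carboxyl activation (retention at the carbinol carbon) gives the trans β-lactone, whose thermal [2+2] cycloreversion with loss of CO2 (decarboxylative olefination) gives the E stilbene; the para-alkoxybenzylic C–O bond ionises easily, so the minor syn acid also funnels to the more stable E alkene.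

**Step 11**
Reactants: 18 1-[(E)-2-{3-[(2E)-3,7-dimethylocta-2,6-dien-1-yl]-4-(methoxymethoxy)phenyl}ethenyl]-3,5-bis(methoxymethoxy)benzene
Product: 19 schweinfurthin I [5-[(E)-2-{3-[(2E)-3,7-dimethylocta-2,6-dien-1-yl]-4-hydroxyphenyl}ethenyl]benzene-1,3-diol]
Conditions: TsOH·H2O (0.3 equiv), MeOH, rt, argon, dark
Reagents that add atoms: none
Why: Acid-catalysed acetal exchange with methanol removes all three MOM groups under conditions mild enough (room temperature, catalytic acid) to leave the geranyl chain and both E olefins unchanged.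

**Compound list**
1 | 3-bromo-4-hydroxybenzaldehyde | O=Cc1ccc(O)c(Br)c1 | starting material
2 | 3-bromo-4-(methoxymethoxy)benzaldehyde | COCOc1ccc(C=O)cc1Br | intermediate
3 | [3-bromo-4-(methoxymethoxy)phenyl]methanol | COCOc1ccc(CO)cc1Br | intermediate
4 | {[3-bromo-4-(methoxymethoxy)phenyl]methoxy}(tert-butyl)dimethylsilane | COCOc1ccc(CO[Si](C)(C)C(C)(C)C)cc1Br | intermediate
5 | geranyl bromide, (2E)-1-bromo-3,7-dimethylocta-2,6-diene | CC(C)=CCC/C(C)=C/CBr | starting material
6 | [5-({[tert-butyl(dimethyl)silyl]oxy}methyl)-2-(methoxymethoxy)phenyl]lithium | [Li]c1cc(CO[Si](C)(C)C(C)(C)C)ccc1OCOC | intermediate (not isolated)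
7 | [5-({[tert-butyl(dimethyl)silyl]oxy}methyl)-2-(methoxymethoxy)phenyl]copper | [Cu]c1cc(CO[Si](C)(C)C(C)(C)C)ccc1OCOC | intermediate (not isolated)
8 | tert-butyl({3-[(2E)-3,7-dimethylocta-2,6-dien-1-yl]-4-(methoxymethoxy)phenyl}methoxy)dimethylsilane | CC(C)=CCC/C(C)=C/Cc1cc(CO[Si](C)(C)C(C)(C)C)ccc1OCOC | intermediate
9 | {3-[(2E)-3,7-dimethylocta-2,6-dien-1-yl]-4-(methoxymethoxy)phenyl}methanol | CC(C)=CCC/C(C)=C/Cc1cc(CO)ccc1OCOC | intermediate
10 | 3-[(2E)-3,7-dimethylocta-2,6-dien-1-yl]-4-(methoxymethoxy)benzaldehyde | CC(C)=CCC/C(C)=C/Cc1cc(C=O)ccc1OCOC | intermediate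
11 | methyl 2-(3,5-dihydroxyphenyl)acetate | COC(=O)Cc1cc(O)cc(O)c1 | starting material
12 | methyl 2-[3,5-bis(methoxymethoxy)phenyl]acetate | COCOc1cc(CC(=O)OC)cc(OCOC)c1 | intermediate
13 | 2-[3,5-bis(methoxymethoxy)phenyl]acetic acid | COCOc1cc(CC(=O)O)cc(OCOC)c1 | intermediate
14 | dilithium 2-[3,5-bis(methoxymethoxy)phenyl]ethene-1,1-diolate | [Li+].[Li+].[O-]C([O-])=Cc1cc(OCOC)cc(OCOC)c1 | intermediate (not isolated)
15 | rac-(2S,3R)-2-[3,5-bis(methoxymethoxy)phenyl]-3-{3-[(2E)-3,7-dimethylocta-2,6-dien-1-yl]-4-(methoxymethoxy)phenyl}-3-hydroxypropanoic acid (anti, one enantiomer drawn) | O=C(O)[C@@H](c1cc(OCOC)cc(OCOC)c1)[C@@H](O)c1ccc(OCOC)c(C/C=C(\C)CCC=C(C)C)c1 | intermediate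
16 | mixed anhydride of 15 with benzenesulfonic acid (acyl benzenesulfonate, rac, one enantiomer drawn) | O=C(OS(=O)(=O)c1ccccc1)[C@@H](c1cc(OCOC)cc(OCOC)c1)[C@@H](O)c1ccc(OCOC)c(C/C=C(\C)CCC=C(C)C)c1 | intermediate (not isolated)
17 | rac-(3S,4R)-3-[3,5-bis(methoxymethoxy)phenyl]-4-{3-[(2E)-3,7-dimethylocta-2,6-dien-1-yl]-4-(methoxymethoxy)phenyl}oxetan-2-one (trans, one enantiomer drawn) | O=C1O[C@@H](c2ccc(OCOC)c(C/C=C(\C)CCC=C(C)C)c2)[C@@H]1c3cc(OCOC)cc(OCOC)c3 | intermediate (not isolated)
18 | 1-[(E)-2-{3-[(2E)-3,7-dimethylocta-2,6-dien-1-yl]-4-(methoxymethoxy)phenyl}ethenyl]-3,5-bis(methoxymethoxy)benzene | CC(C)=CCC/C(C)=C/Cc1cc(/C=C/c2cc(OCOC)cc(OCOC)c2)ccc1OCOC | intermediate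
19 | schweinfurthin I, 5-[(E)-2-{3-[(2E)-3,7-dimethylocta-2,6-dien-1-yl]-4-hydroxyphenyl}ethenyl]benzene-1,3-diol | CC(C)=CCC/C(C)=C/Cc1cc(/C=C/c2cc(O)cc(O)c2)ccc1O | target

**Totals**
Total step count: 11. Longest linear sequence: 9 steps (steps 1–6, then 9–11); the fragment B branch (steps 7–8) joins at step 9.

**Three steps most likely to fail**

Step 9 (aldol). The dianion of 13 can be poorly soluble, and the electron-rich aldehyde 10 may give incomplete conversion or retro-aldol on warming. Fallback: set out from ester 12 and aldehyde 10. Deprotonate 12 with LDA (1.1 equiv, THF, −78 °C) to the soluble ester monoenolate and add 10 at −78 °C under kinetic control. This gives methyl 2-[3,5-bis(methoxymethoxy)phenyl]-3-{3-[(2E)-3,7-dimethylocta-2,6-dien-1-yl]-4-(methoxymethoxy)phenyl}-3-hydroxypropanoate F1 as a syn/anti mixture. Hydrolyse it with LiOH in THF/H2O at 0 °C (or Me3SnOH in 1,2-dichloroethane at 70 °C if retro-aldol intrudes) to come back to the route at acid 15. The diastereomer mixture is tolerated because step 10 converges on the E alkene.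

Step 10 (decarboxylative olefination). Sulfonylation of the benzylic alcohol or sluggish lactonisation could lower the yield, and a stereospecific pathway from residual syn acid would give some Z isomer. Fallback: set out from acid 15 and activate the hydroxyl group instead of the carboxyl group. Heat 15 with N,N-dimethylformamide dineopentyl acetal in CHCl3 at 60 °C. The O-formamidinium carboxylate ionises at the para-alkoxybenzylic carbon and loses CO2 (dehydrative decarboxylation), giving the thermodynamically favoured E stilbene. This comes back to the route directly at 18 and makes no new isolable compound (F0).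

Step 11 (global MOM removal). Brønsted acid can cyclise the ortho-geranyl phenol to a chroman or add methanol to the trisubstituted olefins. Fallback: set out from 18 and trans-protect under non-acidic conditions with TESOTf and 2,2'-bipyridyl (CH2Cl2, 0 °C → rt), which converts aryl MOM ethers into aryl triethylsilyl ethers. This gives 1-[(E)-2-{3-[(2E)-3,7-dimethylocta-2,6-dien-1-yl]-4-(triethylsilyloxy)phenyl}ethenyl]-3,5-bis(triethylsilyloxy)benzene F2. Cleave F2 with TBAF/AcOH in THF at 0 °C to come back to the route at the target 19.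

**Further compounds**
F1 | step 9 | methyl 2-[3,5-bis(methoxymethoxy)phenyl]-3-{3-[(2E)-3,7-dimethylocta-2,6-dien-1-yl]-4-(methoxymethoxy)phenyl}-3-hydroxypropanoate (racemic syn/anti mixture) | COC(=O)C(c1cc(OCOC)cc(OCOC)c1)C(O)c1ccc(OCOC)c(C/C=C(\C)CCC=C(C)C)c1
F0 | step 10 | none | none
F2 | step 11 | 1-[(E)-2-{3-[(2E)-3,7-dimethylocta-2,6-dien-1-yl]-4-(triethylsilyloxy)phenyl}ethenyl]-3,5-bis(triethylsilyloxy)benzene | CC(C)=CCC/C(C)=C/Cc1cc(/C=C/c2cc(O[Si](CC)(CC)CC)cc(O[Si](CC)(CC)CC)c2)ccc1O[Si](CC)(CC)CC
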